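**Retrosynthetic overview**
1. All 19 carbons come from two achiral pieces, aryl methyl ketone 1 and benzaldehyde 2. An aldol condensation joins them to chalcone 3 (C19H20O6, the target minus one oxygen atom).
2. Oxidative dearomatisation of 3 in methanol puts a second OMe para to the phenol OH and gives the prochiral p-quinone monoketal 4.
3. Key disconnection (C1–C5 bond and ester C=O of the target): water adds to C3 of 4 to give hemiketal 5, then C2 shifts from C3 to the ketal carbon C4. C3 leaves the ring as CO2Me, and C4 becomes the stereocentre C1(OMe)(CO2Me) of 6.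
4. Ring order: the phenyl ring is bought. The six-membered carbocycle is bought as an arene, dearomatised in step 2 and contracted to the cyclopentenone in step 3. A chiral Brønsted acid sets the only stereocentre in that last step.

Assumption: 1 is taken as purchasable (sold as a building block for polymethoxyflavones), and the chelated Z-enol drawn for the target is its freely equilibrating, most stable tautomer, so C1 is the only element that needs control.

**Step 1**
Reactants: 1 1-(2-hydroxy-3,4,5,6-tetramethoxyphenyl)ethan-1-one; 2 benzaldehyde
Product: 3 (E)-1-(2-hydroxy-3,4,5,6-tetramethoxyphenyl)-3-phenylprop-2-en-1-one (kanakugiol)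
Conditions: KOH (5 equiv), EtOH/H2O, 0 °C to rt, 24 h; then 1 M HCl to pH 5
Reagents that add atoms: none
Why: Claisen–Schmidt aldol condensation in which only the ketone can enolise and only the aldehyde is a good acceptor, E1cB loss of water gives the conjugated E-enone under thermodynamic control, and the strong OH···O=C bond keeps the chalcone open on mild acidification.

**Step 2**
Reactants: 3 kanakugiol
Product: 4 3,4,4,5,6-pentamethoxy-2-[(E)-3-phenylprop-2-enoyl]cyclohexa-2,5-dien-1-one
Conditions: PhI(OAc)2 (1.05 equiv), dry MeOH, 0 °C, 30 min; evaporation, short Et3N-deactivated SiO2 plug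
Reagents that add atoms: methanol, CO
Why: Oxidative phenol dearomatisation with a λ3-iodane (trivalent iodine), in which ligand exchange at the phenol oxygen is followed by MeOH attack at the para carbon that already carries OMe, giving the p-quinone dimethyl monoketal with no stereocentre because the ketal carbon is prochiral.

**Step 3**
Reactants: 4 3,4,4,5,6-pentamethoxy-2-[(E)-3-phenylprop-2-enoyl]cyclohexa-2,5-dien-1-one
Product: 6 methyl (1S,5Z)-5-[(2E)-1-hydroxy-3-phenylprop-2-en-1-ylidene]-1,2,3-trimethoxy-4-oxocyclopent-2-ene-1-carboxylate, via hemiketal hydrate 5 (not isolated)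
Conditions: 3,3'-bis(2,4,6-triisopropylphenyl)-1,1'-binaphthalene-2,2'-diyl N-(trifluoromethylsulfonyl)phosphoramide (10 mol %) of the appropriate hand for (S)-6, H2O (1.2 equiv, added as water-saturated CH2Cl2), CH2Cl2 (0.02 M), −20 °C, 24–48 h
Reagents that add atoms: water, O
Why: Proposed new method: a chiral-Brønsted-acid-catalysed, desymmetrising hydrative semipinacol (quasi-Favorskii-type) ring contraction of a p-quinone monoketal; C3 of 4 is the β-carbon of a doubly acceptor-activated vinylogous ester, so water adds there reversibly to give hemiketal 5, in which the bifunctional phosphoramide (acidic N–H on one ketal OMe, P=O accepting the hemiketal O–H) triggers loss of one of the two enantiotopic C4 methoxy groups while the electron-rich enol carbon C2 shifts antiperiplanar from C3 to C4 and the hemiketal collapses to CO2Me; the choice of leaving OMe inside the chiral pocket therefore sets C1 (S), reversible hydration lets both C3 epimers of 5 converge (Curtin–Hammett), and the drive is the new ester C=O, the chelated enol and the relief of two adjacent fully substituted sp3 carbons; the closest known reaction types are chiral phosphoric acid catalysed asymmetric semipinacol rearrangements, N-triflylphosphoramide catalysed asymmetric Nazarov cyclisations and acetal substitutions through oxocarbenium/chiral-anion pairs, and the same skeletal change is known in racemic form from the photorearrangement of quinone monoketals and from the humulone to isohumulone acyloin contraction.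

Atom map for step 3 (numbering of 4 → numbering of 6):
- C1=O → C4=O
- C2 → C5
- C3(OMe) → CO2Me, with the carbonyl O coming from water
- C4(OMe)2 → C1(OMe), with one OMe lost as MeOH
- C5(OMe) → C2(OMe)
- C6(OMe) → C3(OMe)

Mass balance: C20H22O7 + H2O → C20H24O8 → C19H20O7 + CH4O.

Sense of induction: this cannot be derived from precedent for a new reaction, so whichever catalyst enantiomer furnishes (S)-6 is the one used. The product configuration is checked by ECD or X-ray, and both hands of the catalyst are equally available. C1 is quaternary and non-enolisable and no step follows, so it cannot be scrambled.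

**Compound list**
1 | 1-(2-hydroxy-3,4,5,6-tetramethoxyphenyl)ethan-1-one | CC(=O)c1c(O)c(OC)c(OC)c(OC)c1OC | starting material
2 | benzaldehyde | O=Cc1ccccc1 | starting material
3 | (E)-1-(2-hydroxy-3,4,5,6-tetramethoxyphenyl)-3-phenylprop-2-en-1-one (kanakugiol) | COc1c(O)c(C(=O)/C=C/c2ccccc2)c(OC)c(OC)c1OC | intermediate
4 | 3,4,4,5,6-pentamethoxy-2-[(E)-3-phenylprop-2-enoyl]cyclohexa-2,5-dien-1-one (p-quinone monoketal) | COC1=C(OC)C(OC)(OC)C(OC)=C(C(=O)/C=C/c2ccccc2)C1=O | intermediate
5 | 5-hydroxy-6-[(2E)-1-hydroxy-3-phenylprop-2-en-1-ylidene]-2,3,4,4,5-pentamethoxycyclohex-2-en-1-one (C3 hydrate of 4, enol form, both hemiketal epimers, not isolated) | COC1=C(OC)C(OC)(OC)C(O)(OC)C(=C(O)/C=C/c2ccccc2)C1=O | intermediate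
6 | methyl (1S,5Z)-5-[(2E)-1-hydroxy-3-phenylprop-2-en-1-ylidene]-1,2,3-trimethoxy-4-oxocyclopent-2-ene-1-carboxylate | COC(=O)[C@@]1(OC)C(OC)=C(OC)C(=O)/C1=C(O)/C=C/c1ccccc1 | target

Total step count: 3. Longest linear sequence: 3.

**Steps most likely to fail**

1. Step 3 (the new reaction). The risks are plain ketal hydrolysis to the quinone, acid-induced Nazarov closure of the C3=C2–C(=O)–CH=CHPh unit before hydration, and low ee. The fallback uses known chemistry, sets out from 4 and comes back at 6. Irradiation of 4 (365 nm LED, flow reactor, MeCN/AcOH/H2O 8:1:1, 10 °C) runs the type A cyclohexadienone photorearrangement established for p-quinone monoketals. It gives racemic 3,4,5,6,6-pentamethoxy-1-[(E)-3-phenylprop-2-enoyl]bicyclo[3.1.0]hex-3-en-2-one F1. The donor–acceptor cyclopropane of this compound opens in the same medium: the C1–C6 bond breaks towards the β-diketone enol, and the dimethoxycarbenium end is hydrolysed to CO2Me. The product is racemic methyl (5Z)-5-[(2E)-1-hydroxy-3-phenylprop-2-en-1-ylidene]-1,2,3-trimethoxy-4-oxocyclopent-2-ene-1-carboxylate F2. Preparative chiral SFC (amylose tris(3,5-dimethylphenylcarbamate) phase, CO2/MeOH) delivers 6 and leaves methyl (1R,5Z)-5-[(2E)-1-hydroxy-3-phenylprop-2-en-1-ylidene]-1,2,3-trimethoxy-4-oxocyclopent-2-ene-1-carboxylate F3.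

2. Step 2. The risks are competing ortho attack giving the o-quinone ketal, iodane-induced side reactions of the 2'-hydroxychalcone unit, and loss of the ketal on handling. The fallback sets out from 3 and comes back at 4. It first oxidises fully and installs the ketal afterwards. PhI(OCOCF3)2 in MeCN/H2O at 0 °C performs the oxidative demethylation of the 4-methoxyphenol and gives 2,3,5-trimethoxy-6-[(E)-3-phenylprop-2-enoyl]cyclohexa-2,5-diene-1,4-dione F4. HC(OMe)3, MeOH and camphorsulfonic acid (5 mol %) at rt then ketalise the carbonyl flanked by two OMe-bearing carbons. That carbonyl receives only one vinylogous-ester donation and is the more electrophilic of the two. Methanol exchange at the ring OMe positions is degenerate.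

3. Step 1. The risks are a sluggish reaction of the doubly ortho-substituted, phenoxide-deactivated ketone, with Cannizzaro loss of the aldehyde, and closure to the flavanone. The fallback sets out from 1 (with 2) and comes back at 3. It separates C–C bond formation from dehydration. The dianion of 1 (LiN(SiMe3)2, 2.2 equiv, THF, −78 °C) adds irreversibly to 2 to give racemic 3-hydroxy-1-(2-hydroxy-3,4,5,6-tetramethoxyphenyl)-3-phenylpropan-1-one F5. This is dehydrated with p-TsOH (5 mol %) in toluene at 40 °C with short contact time, and only water is lost.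

**Further compounds**
F1 | step 3 | racemic 3,4,5,6,6-pentamethoxy-1-[(E)-3-phenylprop-2-enoyl]bicyclo[3.1.0]hex-3-en-2-one | COC1=C(OC)C2(OC)C(OC)(OC)C2(C(=O)/C=C/c3ccccc3)C1=O
F2 | step 3 | racemic methyl (5Z)-5-[(2E)-1-hydroxy-3-phenylprop-2-en-1-ylidene]-1,2,3-trimethoxy-4-oxocyclopent-2-ene-1-carboxylate | COC(=O)C1(OC)C(OC)=C(OC)C(=O)/C1=C(O)/C=C/c1ccccc1
F3 | step 3 | methyl (1R,5Z)-5-[(2E)-1-hydroxy-3-phenylprop-2-en-1-ylidene]-1,2,3-trimethoxy-4-oxocyclopent-2-ene-1-carboxylate | COC(=O)[C@]1(OC)C(OC)=C(OC)C(=O)/C1=C(O)/C=C/c1ccccc1
F4 | step 2 | 2,3,5-trimethoxy-6-[(E)-3-phenylprop-2-enoyl]cyclohexa-2,5-diene-1,4-dione | COC1=C(OC)C(=O)C(C(=O)/C=C/c2ccccc2)=C(OC)C1=O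
F5 | step 1 | racemic 3-hydroxy-1-(2-hydroxy-3,4,5,6-tetramethoxyphenyl)-3-phenylpropan-1-one | COc1c(O)c(C(=O)CC(O)c2ccccc2)c(OC)c(OC)c1OC
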